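The runs were computed on assumed constants; the scatter is artificial.

The reading at 10 d raises first the question of how far a flask has run, so the quantity reckoned here is the share of the X charge still left at that time.

| flask | X | Z | temperature | remark | time |
|---|---|---|---|---|---|
| teal | 0.20 M | 0.057 M | 45 °C | run made earlier |  |
| amber | 0.20 M | 0.18 M | 85 °C | run made earlier |  |
| green | 0.20 M | 0.60 M | 45 °C | run made earlier |  |
| ochre | 0.53 M | 0.20 M | 85 °C | run made earlier |  |
| north-west | 0.80 M | 0.600 M | 120 °C |  | 10 d |
| north | 0.60 M | 0.200 M | 65 °C |  | 10 d |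
| south | 0.40 M | 0.400 M | 80 °C |  | 10 d |
| south-east | 0.30 M | 0.0600 M | 50 °C |  | 10 d |
| south-west | 0.20 M | 0.200 M | 80 °C |  | 10 d |
| east | 0.20 M | 0.120 M | 110 °C |  | 10 d |

| run | time / d | E / % | X / % |
|---|---|---|---|
| teal | 6.00 | 1 | 88 |
| teal | 12.0 | 0 | 77 |
| teal | 15.0 | 0 | 70 |
| teal | 25.0 | 2 | 57 |
| teal | 30.0 | 2 | 52 |
| amber | 1.04 | 10 | 6 |
| amber | 2.08 | 17 | 1 |
| amber | 3.00 | 18 | 2 |
| amber | 4.00 | 19 | 1 |
| amber | 5.00 | 22 | 0 |
| green | 2.50 | 1 | 92 |
| green | 5.00 | 0 | 90 |
| green | 8.00 | 1 | 84 |
| green | 15.0 | 6 | 71 |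
| green | 30.0 | 14 | 50 |
| ochre | 0.417 | 5 | 34 |
| ochre | 0.833 | 9 | 14 |
| ochre | 1.25 | 10 | 3 |
| ochre | 2.50 | 10 | 3 |
| ochre | 5.00 | 12 | 0 |

(scatter of a reading: 2 percentage points)



* the flasks put in order of amount of E, in percent of the X charged, best first, at 10 d (north-west / north / south / south-east / south-west / east)
* the same order at 2.0 d (north-west / north / south / south-east / south-west / east)
* the amount of E, in percent of the X charged of the flask you put first, at 10 d
* the amount of E, in percent of the X charged of the flask you put last, at 10 d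

X falls like a first-order element with a time constant: teal is down to 52% at 30.0 d, and green, with ten times the Z, to 50%, a difference of 2 percentage points, the size of the scatter. The rate constant read from teal is 0.0218 d⁻¹, the first ochre reading gives 2.59 d⁻¹ at 85 °C, and a straight line in ln k between these two temperatures puts it at 0.0396 d⁻¹ at 50 °C and 1.42 d⁻¹ at 80 °C.

South-east is then reckoned to keep 67.3% of its X; this clock share, the X left as the exponential of minus rate constant times time, with the charges not entering it, stands at 9.30% for north. South and south-west are 14.2 time constants in, far beyond south-east, so their E should have stopped rising by the reading. South-east's clock share is higher than north's and higher than the X that teal read at its last reading, where E read 2%, so this reckoning expects E near zero in south-east and puts that flask last. For the top it offers amber's last reading, 22% of E with X reading 0%.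

The forecast, starting from “The first-order loss of X does not depend on Z”, gives south-west > south > north-west > east > north > south-east at 10 d and north-west > south > east > south-west > north > south-east at 2.0 d, with 23% (19% to 28%) first and 0.6% (0.2% to 1.5%) last.

The simulation gives south > north-west > south-west > east > north > south-east at 10 d, and at 2.0 d the forecast's order, north-west > south > east > south-west > north > south-east. South, not south-west, comes first with 28.2%, against the 23% the forecast gave its first flask, south-west, and south-east comes last with 0.546%, inside the forecast's range.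

    Z ⇌ J (K = 1.70, k = 0.00980 h⁻¹, Ea = 121 kJ mol⁻¹, ΔH = −41.0 kJ mol⁻¹)
    Z + D → E (k = 1.40 L mol⁻¹ h⁻¹, Ea = 75.0 kJ mol⁻¹)
    D ⇌ L (K = 1.00, k = 0.0440 h⁻¹, Ea = 116 kJ mol⁻¹, ΔH = −8.00 kJ mol⁻¹)
    X ⇌ G (K = 1.30, k = 0.0230 h⁻¹, Ea = 107 kJ mol⁻¹, ΔH = 25.0 kJ mol⁻¹)
    Z + G → D (k = 0.250 L mol⁻¹ h⁻¹, Ea = 89.0 kJ mol⁻¹)
    X → Q (k = 0.0420 h⁻¹, Ea = 115 kJ mol⁻¹)
    (constants at 80 °C)

South-east holds 65.4% of its X at 10.0 d against the clock share of 67.3%. The neighbouring flask is south-east with 0.51 M of X, which lowers the ratio of Z to X to 0.118 equiv; the clock has no charge in it, so the reckoning stays at 67.3%, and that flask keeps 65% of its X and holds 0.518% of E at 10.0 d.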